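All three C2–aryl bonds are cut at once. The route exploits the fact that C2 of each of the three 2,3-dihydrobenzofuran rings is bonded to the ring oxygen O1 and carries the same 4-oxygenated phenyl group, trans to the aryl group on C3: each C2 can therefore be a planar α-oxy radical born from a carboxylic acid. One light-driven iridium/nickel operation should replace three CO2H groups by three 4-methoxyphenyl groups and set three stereocentres. Its precursor is a triacid of three C3–C4-linked 3-aryl-2,3-dihydrobenzofuran-2-carboxylic acid units with fixed C3 centres, assembled by iterative asymmetric conjugate arylation of one coumarin triflate and ring contraction.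

Key step: step 12

Remark: the oxygen on C4 of unit 1 is carried as its aryl triflate through the key step (a hindered, electron-rich aryl triflate should be ignored by nickel while an aryl iodide is present), so that one coumarin serves all three units and no hydrogenolysis is needed beside the three benzylic C2–O bonds; all esters and acids are handled as C2 epimer mixtures, since the key step erases C2.

Conventions: unit 1 is the dihydrobenzofuran that ends up with the styryl group on C4, unit 2 the middle one, unit 3 the one whose C3 carries the 3,5-dioxygenated phenyl ring; C4 of unit 3 is bonded to C3 of unit 2, and C4 of unit 2 to C3 of unit 1. Tf = CF3SO2; Bpin = 4,4,5,5-tetramethyl-1,3,2-dioxaborolan-2-yl. Diene antipode A is the enantiomer of 2,5-diphenylbicyclo[2.2.2]octa-2,5-diene that, in a trial run with 3 and 4, gives the 4R lactone; antipode B is its mirror image.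

Step 1
Reactants: 1 5,7-dihydroxycoumarin
Product: 2 5-hydroxy-7-methoxycoumarin
Conditions: MeI (1.05 equiv), K2CO3 (1.1 equiv), acetone, 0 °C → rt
Reagents that add atoms: iodomethane, CI
Why: Williamson O-methylation; with one equivalent of base the 7-OH, which lies para to C4a and is not flanked by the peri C4–H, should be alkylated before the 5-OH, and any 5-methyl or dimethyl ether is removed by chromatography.

Step 2
Reactants: 2 5-hydroxy-7-methoxycoumarin
Product: 3 7-methoxy-2-oxo-2H-chromen-5-yl trifluoromethanesulfonate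
Conditions: Tf2O, pyridine, CH2Cl2, 0 °C
Reagents that add atoms: trifluoromethanesulfonic anhydride, O=S(=O)(OS(=O)(=O)C(F)(F)F)C(F)(F)F
Why: O-sulfonylation of the remaining phenol is routine and gives the aryl triflate that later becomes the C4 handle of every unit.

Step 3
Reactants: 3 7-methoxy-2-oxo-2H-chromen-5-yl trifluoromethanesulfonate; 4 3,5-dimethoxyphenylboronic acid
Product: 5 (4R)-4-(3,5-dimethoxyphenyl)-7-methoxy-2-oxochroman-5-yl triflate
Conditions: [RhCl(C2H4)2]2 (3 mol%), diene antipode A (7 mol%), KOH (0.15 equiv), 1,4-dioxane/H2O 10:1, 50 °C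
Reagents that add atoms: none
Why: Hayashi–Miyaura conjugate arylation: the aryl–rhodium formed by transmetalation adds across C3=C4 and water protonates the oxa-π-allyl rhodium, the C2-symmetric diene choosing the enantioface and so setting C4 as R, while the 5-triflate activates the acceptor and is left alone by monovalent rhodium.

Step 4
Reactants: 5 (4R)-4-(3,5-dimethoxyphenyl)-7-methoxy-2-oxochroman-5-yl triflate
Product: 7 methyl (3R)-3-(3,5-dimethoxyphenyl)-6-methoxy-4-(triflyloxy)-2,3-dihydrobenzofuran-2-carboxylate (unit 3 ester triflate; C2 epimers), via 3-bromolactone 6 (not isolated)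
Conditions: LiN(SiMe3)2 (1.05 equiv), THF, −78 °C; NBS (1.0 equiv), −78 °C; then NaOMe (2 equiv), MeOH, −78 → 0 °C
Reagents that add atoms: sodium methoxide, [Na+].[O-]C; N-bromosuccinimide, O=C1CCC(=O)N1Br (its bromine stays only in 6)
Why: enolate α-bromination followed by a ring contraction of the Perkin-rearrangement type: methoxide opens the aryl lactone to the methyl ester and the freed phenoxide displaces the α-bromide (5-exo-tet SN2), which leaves the former C4 (now C3, still R) untouched; the bromide is not isolated because it would lose HBr on handling, the hindered triflate should tolerate brief methoxide at or below 0 °C, and C2 forms as an epimer mixture of no consequence.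

Step 5
Reactants: 7 unit 3 ester triflate
Product: 8 methyl (3R)-3-(3,5-dimethoxyphenyl)-6-methoxy-4-Bpin-2,3-dihydrobenzofuran-2-carboxylate (unit 3 boronate; C2 epimers)
Conditions: PdCl2(dppf) (5 mol%), B2pin2 (1.5 equiv), KOAc (3 equiv), 1,4-dioxane, 90 °C
Reagents that add atoms: bis(pinacolato)diboron, CC1(C)OB(OC1(C)C)B1OC(C)(C)C(C)(C)O1
Why: Miyaura borylation of an aryl triflate by zerovalent palladium with acetate base tolerates the methyl ester and does not touch the sp3 centres.

Step 6
Reactants: 8 unit 3 boronate; 3 7-methoxy-2-oxo-2H-chromen-5-yl trifluoromethanesulfonate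
Product: 9 (4S)-7-methoxy-2-oxo-5-(triflyloxy)chroman-4-yl compound whose chromanone C4 is bonded to C4 of methyl (3R)-3-(3,5-dimethoxyphenyl)-6-methoxy-2,3-dihydrobenzofuran-2-carboxylate (C2 epimers)
Conditions: [RhCl(C2H4)2]2 (5 mol%), diene antipode B (11 mol%), KOH (0.2 equiv), 3 (2.5 equiv), 1,4-dioxane/H2O 10:1, 60 °C
Reagents that add atoms: none
Why: Hayashi–Miyaura conjugate arylation with the pinacol boronate, which transmetalates to the hydroxo-rhodium under aqueous base; the mirror-image diene, not the remote C3 centre of 8, should decide the face and set the new C4 as S, and the cheap coumarin is used in excess to spare the boronate.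

Step 7
Reactants: 9 (4S)-chromanone of step 6
Product: 11 two-unit diester triflate: methyl (3S)-6-methoxy-4-(triflyloxy)-2,3-dihydrobenzofuran-2-carboxylate (unit 2) whose C3 carries C4 of methyl (3R)-3-(3,5-dimethoxyphenyl)-6-methoxy-2,3-dihydrobenzofuran-2-carboxylate (unit 3); both C2 centres epimeric, via 3-bromolactone 10 (not isolated)
Conditions: LiN(SiMe3)2 (1.05 equiv), THF, −78 °C; NBS (1.0 equiv), −78 °C; then NaOMe (2 equiv), MeOH, −78 → 0 °C
Reagents that add atoms: sodium methoxide, [Na+].[O-]C; N-bromosuccinimide, O=C1CCC(=O)N1Br (its bromine stays only in 10)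
Why: enolate bromination and Perkin-type ring contraction as in step 4; one equivalent of amide base at −78 °C should enolise only the unhindered CH2 of the aryl lactone and not the C2–H of the α-alkoxy ester, methoxide cannot scramble a methyl ester, and the new C3 keeps the S configuration set in step 6.

Step 8
Reactants: 11 two-unit diester triflate
Product: 12 two-unit diester boronate (11 with Bpin in place of OTf at C4 of unit 2)
Conditions: PdCl2(dppf) (5 mol%), B2pin2 (1.5 equiv), KOAc (3 equiv), 1,4-dioxane, 90 °C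
Reagents that add atoms: bis(pinacolato)diboron, CC1(C)OB(OC1(C)C)B1OC(C)(C)C(C)(C)O1
Why: Miyaura borylation as in step 5; only one triflate is present and both esters are inert to acetate.

Step 9
Reactants: 12 two-unit diester boronate; 3 7-methoxy-2-oxo-2H-chromen-5-yl trifluoromethanesulfonate
Product: 13 (4R)-7-methoxy-2-oxo-5-(triflyloxy)chroman-4-yl compound whose chromanone C4 is bonded to C4 of unit 2 of the two-unit diester (unit 2 3S, unit 3 3R; C2 epimers)
Conditions: [RhCl(C2H4)2]2 (5 mol%), diene antipode A (11 mol%), KOH (0.2 equiv), 3 (2.5 equiv), 1,4-dioxane/H2O 10:1, 60 °C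
Reagents that add atoms: none
Why: Hayashi–Miyaura conjugate arylation as in step 6, with the diene antipode switched back so that catalyst control sets the new C4 as R.

Step 10
Reactants: 13 (4R)-chromanone of step 9
Product: 15 three-unit triester triflate: unit 1 = methyl (3R)-6-methoxy-4-(triflyloxy)-2,3-dihydrobenzofuran-2-carboxylate, its C3 bonded to C4 of unit 2 (3S), whose C3 is bonded to C4 of unit 3 (3R, with 3,5-dimethoxyphenyl on C3); each unit 6-methoxy and 2-CO2Me; three C2 centres epimeric, via 3-bromolactone 14 (not isolated)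
Conditions: LiN(SiMe3)2 (1.05 equiv), THF, −78 °C; NBS (1.0 equiv), −78 °C; then NaOMe (2 equiv), MeOH, −78 → 0 °C
Reagents that add atoms: sodium methoxide, [Na+].[O-]C; N-bromosuccinimide, O=C1CCC(=O)N1Br (its bromine stays only in 14)
Why: enolate bromination and Perkin-type ring contraction as in steps 4 and 7; the lactone CH2 is again the most acidic and least hindered C–H, and the former C4 becomes C3 of unit 1 with R configuration retained.

Step 11
Reactants: 15 three-unit triester triflate
Product: 16 three-unit triacid triflate (15 with three CO2H groups; C3 centres R, S, R for units 1, 2, 3; three C2 centres epimeric)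
Conditions: LiOH·H2O (6 equiv), THF/H2O 3:1, 0 °C → rt; then cold 1 M HCl to pH 3
Reagents that add atoms: lithium hydroxide, [Li+].[OH-]
Why: saponification of three α-alkoxy methyl esters, which are activated toward hydroxide, under cold conditions that a hindered electron-rich aryl triflate should survive; the C3 centres bear no acidic hydrogen.

Step 12
Reactants: 16 three-unit triacid triflate; 17 4-iodoanisole (3 equiv)
Product: 18 octa-O-methyl tris(dihydrobenzofuran) triflate in which C2 of every dihydrobenzofuran ring carries a 4-methoxyphenyl group trans to the aryl group on C3 (OTf at C4 of unit 1)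
Conditions: Ir[dF(CF3)ppy]2(dtbbpy)PF6 (3 mol%), NiCl2(dme) (30 mol%), 4,4'-di-tert-butyl-2,2'-bipyridine (35 mol%), Cs2CO3 (4.5 equiv), 17 (6 equiv), degassed DMF, blue LEDs (450 nm), 25 °C
Reagents that add atoms: 4-iodoanisole (second equivalent), COc1ccc(I)cc1; 4-iodoanisole (third equivalent), Ic1ccc(OC)cc1
Why: Proposed new method: each carboxylate (formed with Cs2CO3) is oxidised by the photoexcited iridium complex and loses CO2 to give a planar C2 radical stabilised by O1, while the bipyridine–nickel catalyst, after oxidative addition to 4-iodoanisole, traps this radical and the resulting trivalent nickel alkyl–aryl species reductively eliminates the C2–aryl bond, the reduced iridium complex returning nickel to its low-valent state; the cycle runs once per carboxyl group, so three molecules of 17 are built into 18. The closest known reaction type is the single photoredox/nickel decarboxylative arylation of α-oxy carboxylic acids with aryl halides, which here must run three times on one molecule. No ring is closed. Each new C2 centre is set under substrate control by the fixed aryl group on the neighbouring C3, which blocks the cis face so that nickel and then the aryl group enter trans, giving (2R,3R), (2S,3S) and (2R,3R) for units 1, 2 and 3; because the radical is planar, both C2 epimers of each acid converge on the same product. The step needs trans selectivity at three sites, which the C3 substituent of each five-membered ring supplies, and chemoselectivity for the aryl iodide over the C4 triflate of unit 1, which the hindered electron-rich nature of that triflate and the excess of iodide should secure; the carboxylates are oxidised far more easily than the methoxyarenes.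

Step 13
Reactants: 18 octa-O-methyl tris(dihydrobenzofuran) triflate; 19 (E)-2-(4-methoxystyryl)-4,4,5,5-tetramethyl-1,3,2-dioxaborolane
Product: 20 nona-O-methylmiyabenol A (18 with an (E)-4-methoxystyryl group in place of OTf at C4 of unit 1)
Conditions: Pd(OAc)2 (5 mol%), SPhos (10 mol%), K3PO4 (3 equiv), toluene/H2O 10:1, 80 °C
Reagents that add atoms: none
Why: Suzuki–Miyaura coupling: the dialkylbiarylphosphine makes oxidative addition of the hindered triflate to zerovalent palladium fast, the alkenyl boronate transfers its double bond with retention so the E geometry comes from the reagent, and the mild base leaves the six stereocentres alone.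

Step 14
Reactants: 20 nona-O-methylmiyabenol A
Product: 21 miyabenol A
Conditions: BBr3 (30 equiv), CH2Cl2, −78 → 0 °C; MeOH, then aqueous NaHCO3
Reagents that add atoms: none
Why: Lewis-acid cleavage of aryl methyl ethers (boron binds each ether oxygen and bromide removes the methyl group by SN2), run at or below 0 °C so that the benzylic C2–O bonds and the E alkene should stay intact.

Compound list
1 | 5,7-dihydroxycoumarin | O=c1ccc2c(O)cc(O)cc2o1 | starting material
2 | 5-hydroxy-7-methoxycoumarin | O=c1ccc2c(O)cc(OC)cc2o1 | intermediate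
3 | 7-methoxy-2-oxo-2H-chromen-5-yl trifluoromethanesulfonate | O=c1ccc2c(OS(=O)(=O)C(F)(F)F)cc(OC)cc2o1 | intermediate
4 | 3,5-dimethoxyphenylboronic acid | COc1cc(OC)cc(B(O)O)c1 | starting material
5 | (4R)-4-(3,5-dimethoxyphenyl)-7-methoxy-2-oxochroman-5-yl triflate | O=C1C[C@H](c2cc(OC)cc(OC)c2)c2c(OS(=O)(=O)C(F)(F)F)cc(OC)cc2O1 | intermediate
6 | (4R)-3-bromo-4-(3,5-dimethoxyphenyl)-7-methoxy-2-oxochroman-5-yl triflate (C3 epimers, 3,4-trans expected to prevail) | O=C1C(Br)[C@H](c2cc(OC)cc(OC)c2)c2c(OS(=O)(=O)C(F)(F)F)cc(OC)cc2O1 | intermediate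
7 | methyl (3R)-3-(3,5-dimethoxyphenyl)-6-methoxy-4-(triflyloxy)-2,3-dihydrobenzofuran-2-carboxylate (C2 epimers) | O=S(=O)(Oc1cc(OC)cc2c1[C@@H](c1cc(OC)cc(OC)c1)C(C(=O)OC)O2)C(F)(F)F | intermediate
8 | methyl (3R)-3-(3,5-dimethoxyphenyl)-6-methoxy-4-Bpin-2,3-dihydrobenzofuran-2-carboxylate (C2 epimers) | CC1(C)OB(c2cc(OC)cc3c2[C@@H](c2cc(OC)cc(OC)c2)C(C(=O)OC)O3)OC1(C)C | intermediate
9 | methyl (3R)-3-(3,5-dimethoxyphenyl)-6-methoxy-4-[(4S)-7-methoxy-2-oxo-5-(triflyloxy)chroman-4-yl]-2,3-dihydrobenzofuran-2-carboxylate (C2 epimers) | O=C1C[C@@H](c2cc(OC)cc3c2[C@@H](c2cc(OC)cc(OC)c2)C(C(=O)OC)O3)c2c(OS(=O)(=O)C(F)(F)F)cc(OC)cc2O1 | intermediate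
10 | 3-bromo derivative of 9 (4S; C3 of the lactone epimeric) | O=C1C(Br)[C@@H](c2cc(OC)cc3c2[C@@H](c2cc(OC)cc(OC)c2)C(C(=O)OC)O3)c2c(OS(=O)(=O)C(F)(F)F)cc(OC)cc2O1 | intermediate
11 | two-unit diester triflate (unit 2 3S with OTf at C4, unit 3 3R; both C2 epimeric) | O=S(=O)(Oc1cc(OC)cc2c1[C@H](c1cc(OC)cc3c1[C@@H](c1cc(OC)cc(OC)c1)C(C(=O)OC)O3)C(C(=O)OC)O2)C(F)(F)F | intermediate
12 | two-unit diester boronate (Bpin at C4 of unit 2) | CC1(C)OB(c2cc(OC)cc3c2[C@H](c2cc(OC)cc4c2[C@@H](c2cc(OC)cc(OC)c2)C(C(=O)OC)O4)C(C(=O)OC)O3)OC1(C)C | intermediate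
13 | (4R)-7-methoxy-2-oxo-5-(triflyloxy)chroman-4-yl compound bonded to C4 of unit 2 of the two-unit diester | O=C1C[C@H](c2cc(OC)cc3c2[C@H](c2cc(OC)cc4c2[C@@H](c2cc(OC)cc(OC)c2)C(C(=O)OC)O4)C(C(=O)OC)O3)c2c(OS(=O)(=O)C(F)(F)F)cc(OC)cc2O1 | intermediate
14 | 3-bromo derivative of 13 (4R; C3 of the lactone epimeric) | O=C1C(Br)[C@H](c2cc(OC)cc3c2[C@H](c2cc(OC)cc4c2[C@@H](c2cc(OC)cc(OC)c2)C(C(=O)OC)O4)C(C(=O)OC)O3)c2c(OS(=O)(=O)C(F)(F)F)cc(OC)cc2O1 | intermediate
15 | three-unit triester triflate (C3: R, S, R for units 1, 2, 3; three C2 epimeric; OTf at C4 of unit 1) | O=S(=O)(Oc1cc(OC)cc2c1[C@@H](c1cc(OC)cc3c1[C@H](c1cc(OC)cc4c1[C@@H](c1cc(OC)cc(OC)c1)C(C(=O)OC)O4)C(C(=O)OC)O3)C(C(=O)OC)O2)C(F)(F)F | intermediate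
16 | three-unit triacid triflate (C3: R, S, R; three C2 epimeric) | O=S(=O)(Oc1cc(OC)cc2c1[C@@H](c1cc(OC)cc3c1[C@H](c1cc(OC)cc4c1[C@@H](c1cc(OC)cc(OC)c1)C(C(=O)O)O4)C(C(=O)O)O3)C(C(=O)O)O2)C(F)(F)F | intermediate
17 | 4-iodoanisole | COc1ccc(I)cc1 | starting material
18 | octa-O-methyl tris(dihydrobenzofuran) triflate, units 1, 2, 3 = (2R,3R), (2S,3S), (2R,3R) | O=S(=O)(Oc1cc(OC)cc2c1[C@@H](c1cc(OC)cc3c1[C@H](c1cc(OC)cc4c1[C@@H](c1cc(OC)cc(OC)c1)[C@H](c1ccc(OC)cc1)O4)[C@@H](c1ccc(OC)cc1)O3)[C@H](c1ccc(OC)cc1)O2)C(F)(F)F | intermediate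
19 | (E)-2-(4-methoxystyryl)-4,4,5,5-tetramethyl-1,3,2-dioxaborolane | COc1ccc(/C=C/B2OC(C)(C)C(C)(C)O2)cc1 | starting material
20 | nona-O-methylmiyabenol A | COc1ccc(/C=C/c2cc(OC)cc3c2[C@@H](c2cc(OC)cc4c2[C@H](c2cc(OC)cc5c2[C@@H](c2cc(OC)cc(OC)c2)[C@H](c2ccc(OC)cc2)O5)[C@@H](c2ccc(OC)cc2)O4)[C@H](c2ccc(OC)cc2)O3)cc1 | intermediate
21 | miyabenol A | Oc1ccc(/C=C/c2cc(O)cc3c2[C@@H](c2cc(O)cc4c2[C@H](c2cc(O)cc5c2[C@@H](c2cc(O)cc(O)c2)[C@H](c2ccc(O)cc2)O5)[C@@H](c2ccc(O)cc2)O4)[C@H](c2ccc(O)cc2)O3)cc1 | target

Total steps: 14. Longest linear sequence: 14 steps (1 → 21); 4, 17 and 19 are bought, and 3 enters three times.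

Steps most likely to fail

Step 12. The threefold coupling may stall at mono- or bis-arylated acids as the molecule grows more crowded, lose carboxyl groups by protodecarboxylation, or give poor facial selectivity at one of the three sites. The fallback sets out from 7 and installs each anisyl group before the next unit is added, so that every coupling is the known single decarboxylative arylation of one α-oxy acid and can be checked and purified on its own. Hydrolysis of 7 with LiOH should give the unit 3 monoacid F1, and the iridium/nickel conditions of step 12 with 17 should turn it into the (2R,3R)-2-(4-methoxyphenyl) unit 3 triflate F2, which Miyaura borylation converts into the arylated unit 3 boronate F3. Conjugate arylation of 3 with F3 and diene antipode B gives the (4S)-chromanone F4; bromination gives the bromolactone F5, which methoxide contracts to the unit 2 ester F6; hydrolysis gives the unit 2 monoacid F7, a single arylation with 17 gives the bis-arylated two-unit triflate F8, and borylation gives the two-unit boronate F9. Conjugate arylation of 3 with F9 and antipode A gives the (4R)-chromanone F10; bromination gives the bromolactone F11 and ring contraction the unit 1 ester F12; hydrolysis gives the unit 1 monoacid F13, and a last single arylation with 17 comes back to the route at 18.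

Step 9. Carbometalation of the peri-substituted coumarin by the bulky ortho-substituted aryl–rhodium may be slower than protodeboronation of 12, or the resident stereocentres may override the diene and erode facial selectivity. The fallback sets out from 12 and 3 and separates bond formation from stereocontrol. An oxidative Heck arylation (Pd(OAc)2, 1,10-phenanthroline, O2, DMF, 80 °C) should give the achiral-at-C4 4-arylcoumarin F14. A CuH-catalysed asymmetric conjugate reduction (Cu(OAc)2, the DTBM-SEGPHOS antipode that gives 4R, diethoxymethylsilane, t-BuOH, toluene) then sets C4 and comes back to the route at 13.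

Step 10. Proton exchange between the lactone enolate and the more acidic bromolactone may give dibromide plus unreacted 13, and loss of HBr from 14 may give a 4-arylcoumarin and so erase C4. The fallback sets out from 13 and replaces halogen by oxygen. The lithium enolate is hydroxylated with 2-(phenylsulfonyl)-3-phenyloxaziridine to the 3-hydroxylactone F15, which cannot be over-oxidised or eliminate under these conditions. K2CO3 in MeOH opens it to the hydroxy ester phenol F16. A Mitsunobu reaction (PPh3, DIAD, THF) closes the five-membered ether by phenol attack on the activated secondary alcohol and comes back to the route at 15.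

Further compounds
F1 | step 12 | (3R)-3-(3,5-dimethoxyphenyl)-6-methoxy-4-(triflyloxy)-2,3-dihydrobenzofuran-2-carboxylic acid (C2 epimers) | O=S(=O)(Oc1cc(OC)cc2c1[C@@H](c1cc(OC)cc(OC)c1)C(C(=O)O)O2)C(F)(F)F
F2 | step 12 | (2R,3R)-3-(3,5-dimethoxyphenyl)-6-methoxy-2-(4-methoxyphenyl)-2,3-dihydrobenzofuran-4-yl triflate | O=S(=O)(Oc1cc(OC)cc2c1[C@@H](c1cc(OC)cc(OC)c1)[C@H](c1ccc(OC)cc1)O2)C(F)(F)F
F3 | step 12 | 4-Bpin analogue of F2 | CC1(C)OB(c2cc(OC)cc3c2[C@@H](c2cc(OC)cc(OC)c2)[C@H](c2ccc(OC)cc2)O3)OC1(C)C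
F4 | step 12 | (4S)-7-methoxy-2-oxo-5-(triflyloxy)chroman-4-yl compound bonded to C4 of arylated unit 3 | O=C1C[C@@H](c2cc(OC)cc3c2[C@@H](c2cc(OC)cc(OC)c2)[C@H](c2ccc(OC)cc2)O3)c2c(OS(=O)(=O)C(F)(F)F)cc(OC)cc2O1
F5 | step 12 | 3-bromo derivative of F4 | O=C1C(Br)[C@@H](c2cc(OC)cc3c2[C@@H](c2cc(OC)cc(OC)c2)[C@H](c2ccc(OC)cc2)O3)c2c(OS(=O)(=O)C(F)(F)F)cc(OC)cc2O1
F6 | step 12 | unit 2 methyl ester triflate (3S; C2 epimers) bonded to arylated unit 3 | O=S(=O)(Oc1cc(OC)cc2c1[C@H](c1cc(OC)cc3c1[C@@H](c1cc(OC)cc(OC)c1)[C@H](c1ccc(OC)cc1)O3)C(C(=O)OC)O2)C(F)(F)F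
F7 | step 12 | carboxylic acid of F6 | O=S(=O)(Oc1cc(OC)cc2c1[C@H](c1cc(OC)cc3c1[C@@H](c1cc(OC)cc(OC)c1)[C@H](c1ccc(OC)cc1)O3)C(C(=O)O)O2)C(F)(F)F
F8 | step 12 | bis-arylated two-unit triflate, unit 2 (2S,3S), unit 3 (2R,3R) | O=S(=O)(Oc1cc(OC)cc2c1[C@H](c1cc(OC)cc3c1[C@@H](c1cc(OC)cc(OC)c1)[C@H](c1ccc(OC)cc1)O3)[C@@H](c1ccc(OC)cc1)O2)C(F)(F)F
F9 | step 12 | 4-Bpin analogue of F8 | CC1(C)OB(c2cc(OC)cc3c2[C@H](c2cc(OC)cc4c2[C@@H](c2cc(OC)cc(OC)c2)[C@H](c2ccc(OC)cc2)O4)[C@@H](c2ccc(OC)cc2)O3)OC1(C)C
F10 | step 12 | (4R)-7-methoxy-2-oxo-5-(triflyloxy)chroman-4-yl compound bonded to C4 of unit 2 of the bis-arylated two-unit fragment | O=C1C[C@H](c2cc(OC)cc3c2[C@H](c2cc(OC)cc4c2[C@@H](c2cc(OC)cc(OC)c2)[C@H](c2ccc(OC)cc2)O4)[C@@H](c2ccc(OC)cc2)O3)c2c(OS(=O)(=O)C(F)(F)F)cc(OC)cc2O1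
F11 | step 12 | 3-bromo derivative of F10 | O=C1C(Br)[C@H](c2cc(OC)cc3c2[C@H](c2cc(OC)cc4c2[C@@H](c2cc(OC)cc(OC)c2)[C@H](c2ccc(OC)cc2)O4)[C@@H](c2ccc(OC)cc2)O3)c2c(OS(=O)(=O)C(F)(F)F)cc(OC)cc2O1
F12 | step 12 | unit 1 methyl ester triflate (3R; C2 epimers) bonded to the bis-arylated units 2 and 3 | O=S(=O)(Oc1cc(OC)cc2c1[C@@H](c1cc(OC)cc3c1[C@H](c1cc(OC)cc4c1[C@@H](c1cc(OC)cc(OC)c1)[C@H](c1ccc(OC)cc1)O4)[C@@H](c1ccc(OC)cc1)O3)C(C(=O)OC)O2)C(F)(F)F
F13 | step 12 | carboxylic acid of F12 | O=S(=O)(Oc1cc(OC)cc2c1[C@@H](c1cc(OC)cc3c1[C@H](c1cc(OC)cc4c1[C@@H](c1cc(OC)cc(OC)c1)[C@H](c1ccc(OC)cc1)O4)[C@@H](c1ccc(OC)cc1)O3)C(C(=O)O)O2)C(F)(F)F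
F14 | step 9 | 4-aryl-7-methoxy-2-oxo-2H-chromen-5-yl triflate whose aryl group is C4 of unit 2 of the two-unit diester | O=c1cc(-c2cc(OC)cc3c2[C@H](c2cc(OC)cc4c2[C@@H](c2cc(OC)cc(OC)c2)C(C(=O)OC)O4)C(C(=O)OC)O3)c2c(OS(=O)(=O)C(F)(F)F)cc(OC)cc2o1
F15 | step 10 | 3-hydroxy derivative of 13 (4R; C3 of the lactone epimeric) | O=C1C(O)[C@H](c2cc(OC)cc3c2[C@H](c2cc(OC)cc4c2[C@@H](c2cc(OC)cc(OC)c2)C(C(=O)OC)O4)C(C(=O)OC)O3)c2c(OS(=O)(=O)C(F)(F)F)cc(OC)cc2O1
F16 | step 10 | methyl 2-hydroxy-3-[2-hydroxy-4-methoxy-6-(triflyloxy)phenyl]propanoate carrying C4 of unit 2 of the two-unit diester on C3 | COC(=O)C(O)[C@H](c1cc(OC)cc2c1[C@H](c1cc(OC)cc3c1[C@@H](c1cc(OC)cc(OC)c1)C(C(=O)OC)O3)C(C(=O)OC)O2)c1c(O)cc(OC)cc1OS(=O)(=O)C(F)(F)F
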